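- Begin with Z, the reagent in the reaction phase: this flask receives it from G in the second phase.

X 0.079 M; G 3.00 equiv; time 40 min; volume of the second phase over the first 0.25

- how much X.Z and L and J together there is at 40 min, in percent of the X charged
- concentration of X.Z in solution at 40 min, in percent of saturation

- amounts and yields of X.Z count L and J too
- in the second phase: G, L; everything else is in the first
- charges count per volume of the first phase; a concentration in a rate is the amount of a species over the volume of its own phase; every rate counts per litre of the first phase
- given per volume of solution although it is solid: J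
- run time (flask): 40 min

    Z ⇌ G, rate k1*([Z] - [G]/K1) per volume of the first phase (K1 = 14, k1 = 3.0 × 10⁻⁴ s⁻¹)
    X + Z → X.Z (k2 = 0.010 L mol⁻¹ s⁻¹)
    X.Z ⇌ L, rate k3*([X.Z] - [L]/K3) per volume of the first phase (K3 = 3.3, k3 = 0.0077 s⁻¹)
    X.Z → D (k4 = 0.0024 s⁻¹)
    X ⇌ E (K5 = 0.47, k5 = 0.0051 s⁻¹)
    J ⇌ X.Z, rate k6*(cs6 - [X.Z]) while solid is left; crystals form when [X.Z] > cs6 (cs6 = 2.6 mM, k6 = 0.015 s⁻¹)

- In this flask, X and E relax with a half-life of 0.724 min, faster than the 15 min half-life of Z by step 2. So free X is reckoned as 68.0% of the pool of X and E.
- G as charged feeds Z at 0.00122 M min⁻¹.
- Z leaves by reaction with free X, pseudo-first-order at 0.0322 min⁻¹, and by return to G at 0.018 min⁻¹.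
- Feed divided by both exits gives the plateau of Z, 0.0243 M.
- The bench rule holds Z at this plateau throughout. Then 39.6% of the X charged is made.
- The border of that rule is the rise time of Z, the inverse of both exits: 19.9 min. Run time over rise time is 2.01, so the reckoning puts this flask below the plateau for much of its run.
- With the rise counted, Z reaches 0.0210 M at 40 min, and the share made falls to 22.5%.
- y counts what stays of that share. Dissolved X.Z has a half-life of 4.8 min by step 4 alone, short against 40 min.
- The rate of making at 40 min over k4 points to 181% of saturation, so this reckoning expects crystals and stops there.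
- The forecast gives y as 7.7% and sat as 105%, on the ground that “The slow feed of Z from the second phase limits the reaction”.
- The simulation gives y as 7.48% and sat as 105%.

- At 40.0 min this flask reads Z at 0.0200 M against the plateau of 0.0243 M and the reckoned 0.0210 M, and X.Z in all its forms with D at 19.4% against the reckoned 22.5%. The drag of the uptake of G as Z holds back a part of the yield: without that drag, this flask gives y as 31.2% instead of 7.48%. That is 24 percentage points, or 26% of what y falls short of the whole charge.

- With 0.20 M of X and the same equivalents, the reckoning gives a rise time of 10.0 min and a plateau of 0.0310 M. At 40.0 min that neighbour flask reads Z at 0.0324 M, with y at 22.1%, of which 18.5% is J.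

The rate constants are made up; the rest is arithmetic.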